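The target is the product I want, and it forms from the substrate by a reversible step while other steps lead away from both.

    target ⇌ isomer of the product B (K1 = 0.45, k1 = 0.174 s⁻¹)
    substrate ⇌ third isomer (K2 = 13.4, k2 = 0.00393 s⁻¹)
    2 substrate → self-condensation product (k3 = 0.114 M⁻¹ s⁻¹)
    substrate ⇌ isomer of the product A (K4 = 2.7, k4 = 0.0715 s⁻¹)
    substrate ⇌ target (K5 = 0.43, k5 = 0.156 s⁻¹)

the same everywhere: substrate 0.91 M
- elm: a single well-mixed tank run continuously and read at steady state, 20 s in it on average
- ash: everything together in a closed stirred flask, run for 20 s; time 20 s

- percentages count the substrate that a species holds: one self-condensation product counts as two
- a step written with two of one species runs at k times the square of its concentration and takes two of it each time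
- the stated concentrations are those of everything mixed, before any reaction; amounts are the same in each set-up
- run time (ash): 20 s

1. the set-up with the highest share of target in all that became target or isomer of the product A or third isomer or isomer of the product B, at the outlet or at the end ("none" if the first two lie within 2 percentage points) (elm / ash / none)
2. share of target in all that became target or isomer of the product A or third isomer or isomer of the product B, at the outlet or at the end, elm
3. share of target in all that became target or isomer of the product A or third isomer or isomer of the product B, at the outlet or at the end, ash

1. I build a scale first. Suppose every reversible step stands at its K, and give substrate the weight 1. Target then weighs 0.43, isomer of the product B 0.194, isomer of the product A 2.7 and third isomer 13.4. Substrate cancels, so self-condensation does not enter. Target's share is 2.57 %. This equilibrium share is the zero of my scale.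

2. Now the ladder, each half-life counting one direction, with the way back not counted. Target returns to substrate in 1.91 s, substrate gives target in 4.44 s, and target gives isomer of the product B in 3.98 s. Each is shorter than the 20 s of ash. So these three species keep pace with one another.

3. Self-condensation has a first half-life of 4.82 s at the charge, and substrate gives isomer of the product A in 9.69 s. Both are shorter than 20 s, so substrate falls in ash, and target falls with it.

4. Isomer of the product A returns in 26.2 s, longer than 20 s. So it gathers in ash.

5. Third isomer forms in 176 s, far longer than 20 s, yet its weight is the heaviest on the scale. Without that weight the share is 12.9 %, which is higher than the zero. I expect both set-ups above this value, but my scale gives no order between them.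

The forecast says 23.8 % for elm and 17.4 % for ash, so elm. Its picture of ash: “Target forms quickly, then drains back to substrate”.

The simulation gives 23.8 % for elm and 17.3 % for ash, so elm stands higher, and both lie above 12.9 %. Ash stands below elm partly because target returns to substrate: with that back reaction struck out in both, the gap shrinks from 6.4 percentage points to 1.7 points, and elm no longer wins. Left for 200 s, ash reads 8.58 %, below 12.9 % and above the zero of 2.57 %.

(The numbers were set for the occasion.)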